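## Retrosynthetic overview

- Target ⇒ α'-aryl enone (6-aryl-carvotanacetone): the ring alkene and the benzylic C–H come from a reductive 1,3-transposition of the enone (tosylhydrazone, catecholborane). The ketone is only a traceless handle.
- α'-Aryl enone ⇒ magnolol + (R)-carvotanacetone: the aryl–C(sp3) bond joins two carbons that are both nucleophilic by nature (phenol ortho-carbon, ketone α'-carbon). The enolate carbon is reversed to an enolonium-type electrophile by Cu(II) oxidation, and the new stereocentre is set trans to isopropyl.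
- (R)-Carvotanacetone ⇒ (R)-(−)-carvone by selective hydrogenation; the isopropyl-bearing stereocentre comes from the chiral pool.
- No ring is formed: the cyclohexene ring is that of carvone and the biaryl is that of magnolol.

Assumption: magnolol and (R)-(−)-carvone are taken as cheap commercial materials; the target is read as the trans (1S,6S)-cyclohexenyl isomer, which maps onto (R)-carvone without any inversion.

## Route

Step 1
Reactants: 1 (R)-(−)-carvone
Product: 2 (R)-carvotanacetone [(5R)-2-methyl-5-(propan-2-yl)cyclohex-2-en-1-one]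
Conditions: H2 (1 atm), RhCl(PPh3)3 (1 mol%), benzene, rt
Reagents that add atoms: none
Why: Chemoselective homogeneous hydrogenation (Wilkinson's catalyst) reduces the unhindered 1,1-disubstituted isopropenyl alkene much faster than the trisubstituted conjugated enone alkene, so the enone and the chiral-pool stereocentre are untouched and no new stereocentre is formed.

Step 2
Reactants: 2 (R)-carvotanacetone (1.0 equiv); 3 magnolol (2.0 equiv, excess recovered)
Product: 6 (5S,6R)-6-[2,2'-dihydroxy-5,5'-di(prop-2-en-1-yl)biphenyl-3-yl]-2-methyl-5-(propan-2-yl)cyclohex-2-en-1-one, via lithium dienolate 4 (not isolated), via dilithium magnolate 5 (not isolated)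
Conditions: LiHMDS (5.5 equiv), THF, −78 °C, 30 min; Cu(II) 2-ethylhexanoate (2.2 equiv), −78 °C → rt; aq NH4Cl
Reagents that add atoms: none
Why: Proposed new method: LiHMDS gives the kinetic cross-conjugated α'-enolate 4 and the bis-phenolate 5, Cu(II) oxidises the enolate carbon by one electron to an electrophilic α-keto radical/Cu(III) enolate (an enolonium equivalent, i.e. the normally nucleophilic α'-carbon now reacts as the electrophile), this is attacked by the only free ortho carbon of the copper-bound phenolate (para position blocked by allyl), and a second Cu(II) plus tautomerisation restores the phenol; the bond forms anti to the neighbouring isopropyl group and the new benzylic α-centre is epimerisable under the basic conditions, so the trans (5S,6R) isomer results; the closest known reaction type is the Cu(II)- or Fe(III)-mediated oxidative heterocoupling of lithium enolates (carvone included) with indolide or pyrrolide anions, together with iron-catalysed oxidative cross-coupling of phenols with 1,3-dicarbonyl compounds.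

Step 3
Reactants: 6 (5S,6R)-6-[2,2'-dihydroxy-5,5'-di(prop-2-en-1-yl)biphenyl-3-yl]-2-methyl-5-(propan-2-yl)cyclohex-2-en-1-one
Product: 10 3-[(1S,6S)-3-methyl-6-(propan-2-yl)cyclohex-2-en-1-yl]-5,5'-di(prop-2-en-1-yl)biphenyl-2,2'-diol (CNP0249009.1), via tosylhydrazone 7 (not isolated), via N,O,O-triboryl tosylhydrazine 8 (not isolated), via allylic diazene 9 (not isolated)
Conditions: TsNHNH2 (1.2 equiv), PPTS (5 mol%), MeOH, 45 °C, then evaporate (PhMe azeotrope); catecholborane (5 equiv), CHCl3, 0 °C → rt; NaOAc·3H2O (6 equiv), reflux 1 h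
Reagents that add atoms: none
Why: Kabalka-type reductive 1,3-transposition of an α,β-unsaturated tosylhydrazone: condensation gives 7, catecholborane adds H–B across C=N (the allyl alkenes are inert to it at or below rt and the phenols are only transiently O-borylated) to give 8, acetate-induced loss of sulfinate gives diazene 9, and its retro-ene loss of N2 delivers hydrogen to the former β-carbon and moves the double bond to the position between the former carbonyl carbon and the methyl-bearing carbon, so oxygen is removed without creating a stereocentre and the two existing centres (the epimerisable one already in its thermodynamic trans form) are retained.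

## Compound list

1 | (R)-(−)-carvone, (5R)-2-methyl-5-(prop-1-en-2-yl)cyclohex-2-en-1-one | CC1=CC[C@H](CC1=O)C(C)=C | starting material
2 | (R)-carvotanacetone, (5R)-2-methyl-5-(propan-2-yl)cyclohex-2-en-1-one | CC1=CC[C@H](CC1=O)C(C)C | intermediate
3 | magnolol, 5,5'-di(prop-2-en-1-yl)biphenyl-2,2'-diol | C=CCc1ccc(O)c(-c2cc(CC=C)ccc2O)c1 | starting material
4 | lithium (3S)-6-methyl-3-(propan-2-yl)cyclohexa-1,5-dien-1-olate (kinetic cross-conjugated dienolate of 2) | CC1=CC[C@H](C=C1[O-])C(C)C.[Li+] | intermediate
5 | dilithium magnolate (dilithium 5,5'-di(prop-2-en-1-yl)biphenyl-2,2'-diolate) | C=CCc1ccc([O-])c(-c2cc(CC=C)ccc2[O-])c1.[Li+].[Li+] | intermediate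
6 | (5S,6R)-6-[2,2'-dihydroxy-5,5'-di(prop-2-en-1-yl)biphenyl-3-yl]-2-methyl-5-(propan-2-yl)cyclohex-2-en-1-one (aryl and isopropyl trans) | C=CCc1ccc(O)c(-c2cc(CC=C)cc([C@@H]3C(=O)C(C)=CC[C@H]3C(C)C)c2O)c1 | intermediate
7 | N-tosylhydrazone of 6 (C=N geometry not assigned; 5S,6R) | C=CCc1ccc(O)c(-c2cc(CC=C)cc([C@@H]3C(=NNS(=O)(=O)c4ccc(C)cc4)C(C)=CC[C@H]3C(C)C)c2O)c1 | intermediate
8 | hydroboration adduct of 7: N-(1,3,2-benzodioxaborol-2-yl) tosylhydrazine with both phenols as O-(1,3,2-benzodioxaborol-2-yl) ethers (N-bearing ring carbon unassigned; the other two centres as in 6) | C=CCc1ccc(OB2Oc3ccccc3O2)c(-c2cc(CC=C)cc([C@@H]3C(N(NS(=O)(=O)c4ccc(C)cc4)B4Oc5ccccc5O4)C(C)=CC[C@H]3C(C)C)c2OB2Oc3ccccc3O2)c1 | intermediate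
9 | allylic monoalkyl diazene (N=NH on the former carbonyl carbon, that carbon unassigned; phenols free) | C=CCc1ccc(O)c(-c2cc(CC=C)cc([C@@H]3C(N=N)C(C)=CC[C@H]3C(C)C)c2O)c1 | intermediate
10 | 3-[(1S,6S)-3-methyl-6-(propan-2-yl)cyclohex-2-en-1-yl]-5,5'-di(prop-2-en-1-yl)biphenyl-2,2'-diol (CNP0249009.1) | C=CCc1ccc(O)c(-c2cc(CC=C)cc([C@@H]3C=C(C)CC[C@H]3C(C)C)c2O)c1 | target

## Step count and risk

Total steps: 3. Longest linear sequence: 3 (1 → 2 → 6 → 10; magnolol 3 enters at step 2 as bought).

Steps most likely to fail, in order of risk: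

**Step 2 (oxidative enolate–phenolate coupling).** Risks are oxidative oligomerisation of magnolate, enolate homodimer, O- instead of C-coupling, double coupling, and aromatisation of oxidised 2 to carvacrol. The fallback sets out from 2 and comes back to the route at 6. It replaces the one-electron oxidation by a discrete two-electron enolonium. Compound 2 is converted with LDA and TMSCl in THF at −78 °C into the kinetic cross-conjugated silyl dienol ether {[(3S)-6-methyl-3-(propan-2-yl)cyclohexa-1,5-dien-1-yl]oxy}trimethylsilane F1. F1 is added to PhI(OH)OTs/BF3·OEt2 in CH2Cl2 at −78 °C to give the O-bound phenyl(tosyloxy)-λ3-iodanyl enolonium species F2, which is not isolated. Magnolol 3 (3 equiv) is then added at −78 °C, so that its free ortho carbon attacks the electrophilic α'-carbon in a Friedel–Crafts sense with loss of iodobenzene. Brief DBU equilibration of the α-centre gives trans 6.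

**Step 3 (hydrazone formation and reductive transposition).** Risks are slow condensation at the hindered carbonyl, acid-promoted cyclodehydration of the ortho-hydroxyaryl ketone to a benzofuran, and incomplete reduction. The fallback sets out from 6 and comes back at 10. It fixes the alkene position through a regiodefined enolate instead of a hydrazone. Both phenols are silylated (TBSCl, imidazole, DMF, 50 °C) to give the bis-TBS ether of 6, F3. Conjugate reduction with L-Selectride (THF, −78 °C) and trapping of the resulting enolate with Comins' reagent gives the enol triflate (5S,6R)-6-aryl-2-methyl-5-(propan-2-yl)cyclohex-1-en-1-yl trifluoromethanesulfonate F4, whose double bond already lies between the former carbonyl carbon and the methyl-bearing carbon. Palladium-catalysed formate reduction (Pd(OAc)2, PPh3, HCO2H, Bu3N, DMF, 60 °C) replaces OTf by H to give the bis-TBS ether of 10, F5. TBAF in THF at 0 °C then releases 10.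

**Step 1 (selective hydrogenation).** The risk is over-reduction of the enone alkene. The fallback sets out from 1 and comes back at 2. It avoids H2 altogether: Markovnikov addition of HBr (HBr/AcOH, 0 °C) to the isopropenyl group gives the tertiary bromide (5R)-5-(2-bromopropan-2-yl)-2-methylcyclohex-2-en-1-one F6. Radical debromination (Bu3SnH, AIBN, benzene, 80 °C) then gives 2 with the enone intact.

## Further compounds

F1 | step 2 | {[(3S)-6-methyl-3-(propan-2-yl)cyclohexa-1,5-dien-1-yl]oxy}trimethylsilane | CC1=CC[C@H](C=C1O[Si](C)(C)C)C(C)C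
F2 | step 2 | O-bound phenyl(tosyloxy)-λ3-iodanyl enolonium species derived from 2 | CC1=CC[C@H](C=C1O[I](c1ccccc1)OS(=O)(=O)c1ccc(C)cc1)C(C)C
F3 | step 3 | bis(tert-butyldimethylsilyl) ether of 6 | C=CCc1ccc(O[Si](C)(C)C(C)(C)C)c(-c2cc(CC=C)cc([C@@H]3C(=O)C(C)=CC[C@H]3C(C)C)c2O[Si](C)(C)C(C)(C)C)c1
F4 | step 3 | (5S,6R)-6-[2,2'-bis(tert-butyldimethylsilyloxy)-5,5'-di(prop-2-en-1-yl)biphenyl-3-yl]-2-methyl-5-(propan-2-yl)cyclohex-1-en-1-yl trifluoromethanesulfonate | C=CCc1ccc(O[Si](C)(C)C(C)(C)C)c(-c2cc(CC=C)cc([C@@H]3C(OS(=O)(=O)C(F)(F)F)=C(C)CC[C@H]3C(C)C)c2O[Si](C)(C)C(C)(C)C)c1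
F5 | step 3 | bis(tert-butyldimethylsilyl) ether of 10 | C=CCc1ccc(O[Si](C)(C)C(C)(C)C)c(-c2cc(CC=C)cc([C@@H]3C=C(C)CC[C@H]3C(C)C)c2O[Si](C)(C)C(C)(C)C)c1
F6 | step 1 | (5R)-5-(2-bromopropan-2-yl)-2-methylcyclohex-2-en-1-one | CC1=CC[C@H](CC1=O)C(C)(C)Br
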